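The unbranched, ring-free C1–C26 acyl chain carries no handle, so a temporary alkene is placed at C10–C11 and the chain is cut there. Undec-10-enoic acid (1) and 2-phenylethanol (2) are condensed to the alkenyl ester 3, which already holds the phenethyl ester and C1–C10 capped by a sacrificial terminal =CH2. Ruthenium-catalysed cross-metathesis of 3 with 1-heptadecene (4) creates the C10=C11 bond, and with it the whole C26 skeleton, in one operation, with ethene as the only co-product, giving alkene 5. Hydrogenation then delivers the target 6. The key step exploits the featureless acyclic chain; the benzene ring is a spectator, and no ring or stereocentre is formed.

Key step: step 2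

Remark: the alcohol part is the 2-phenylethyl group, so the target has no stereocentre and is achiral; 5 is written as the E isomer expected to predominate, and any Z isomer formed alongside is carried forward because step 3 removes the double bond.

Step 1
Reactants: 1 undec-10-enoic acid; 2 2-phenylethanol
Product: 3 2-phenylethyl undec-10-enoate
Conditions: 1 (1.1 equiv), p-TsOH·H2O (5 mol%), toluene, reflux, Dean–Stark; aq. Na2CO3 wash, short SiO2 plug
Reagents that add atoms: none
Why: Fischer esterification of an unhindered primary alcohol with an unhindered aliphatic acid should be driven to completion by azeotropic removal of water, while the isolated terminal alkene and the arene are inert to catalytic sulfonic acid in refluxing toluene.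

Step 2
Reactants: 3 2-phenylethyl undec-10-enoate; 4 1-heptadecene
Product: 5 2-phenylethyl (E)-hexacos-10-enoate
Conditions: 4 (3 equiv, GC-pure), Grubbs II (2 mol%), 1,4-benzoquinone (10 mol%), CH2Cl2 (0.3 M), 40 °C, Ar sparge; SiO2 (hexane to strip hydrocarbons, then hexane/EtOAc)
Reagents that add atoms: none
Why: The step is an olefin cross-metathesis by the Chauvin mechanism, in which the ruthenium alkylidene adds [2+2] to each terminal alkene to give a ruthenacyclobutane whose cycloreversion passes the alkylidene on, so that the C10 alkylidene of 3 and the C16 alkylidene of 4 end up joined as the C10=C11 bond while the two terminal CH2 groups leave as ethene. The closest known reaction type is the ruthenium–carbene cross-metathesis of two monosubstituted (Type I) alkenes, routine for ω-alkenoates and 1-alkenes. No ring is closed and no stereocentre is created, and the geometry of the new alkene is of no consequence since it is saturated in step 3. The selectivity required is cross- over self-coupling; as both partners react at similar rates it is secured statistically by the threefold excess of 4, and because the self-coupled ester stays metathesis-active it should be drawn back into the product pool by secondary metathesis while ethene is purged. A second requirement is that the double bond does not migrate, since that would alter the chain length; the benzoquinone additive (to intercept ruthenium hydrides), the moderate temperature and stopping once 3 is consumed address this. The ester and the arene are remote from the alkene and should neither bind nor react with the catalyst.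

Step 3
Reactants: 5 2-phenylethyl (E)-hexacos-10-enoate
Product: 6 2-phenylethyl hexacosanoate
Conditions: H2 (1 atm), 10% Pd/C, EtOAc, rt to 40 °C; Celite filtration, recrystallisation from acetone
Reagents that add atoms: none
Why: Heterogeneous catalytic hydrogenation should saturate the unhindered 1,2-disubstituted alkene of either geometry under conditions where the ester C–O bond, which sits on a homobenzylic and not a benzylic carbon, is not prone to hydrogenolysis and the benzene ring is not reduced.

Compound list
1 | undec-10-enoic acid | C=CCCCCCCCCC(=O)O | starting material
2 | 2-phenylethanol | OCCc1ccccc1 | starting material
3 | 2-phenylethyl undec-10-enoate | C=CCCCCCCCCC(=O)OCCc1ccccc1 | intermediate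
4 | 1-heptadecene (heptadec-1-ene) | C=CCCCCCCCCCCCCCCCC | starting material
5 | 2-phenylethyl (E)-hexacos-10-enoate | CCCCCCCCCCCCCCC/C=C/CCCCCCCCC(=O)OCCc1ccccc1 | intermediate
6 | 2-phenylethyl hexacosanoate (phenylethyl n-hexacosanoate) | CCCCCCCCCCCCCCCCCCCCCCCCCC(=O)OCCc1ccccc1 | target

Total step count: 3
Longest linear sequence: 3 steps (1 → 3 → 5 → 6)

Steps most likely to fail

Step 2 (cross-metathesis). Self-coupling of each alkene may take too large a share of the material. Double-bond migration by ruthenium hydride species formed on catalyst decay, followed by metathesis of the migrated alkenes, may also scramble the chain length into homologues that cannot be separated. The fallback sets out from 3 and fixes both chain lengths through the reagents. Ozonolysis of 3 (O3, CH2Cl2, −78 °C, then PPh3) should cleave the terminal alkene to the aldehyde 2-phenylethyl 10-oxodecanoate F1. Wittig olefination of F1 with the ylide generated from commercial hexadecyltriphenylphosphonium bromide and NaHMDS (THF, −78 °C to rt) should form the same C10=C11 bond and give 2-phenylethyl (Z)-hexacos-10-enoate F2; the ester is expected to survive because non-stabilised ylides add to aldehydes far faster than to esters at low temperature. Hydrogenation of F2 under the conditions of step 3 brings the fallback back to the route at 6.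

Step 3 (hydrogenation). The heterogeneous reduction may stall because the waxy substrate and product dissolve poorly and coat the catalyst, or because residual ruthenium poisons the palladium surface. The fallback sets out from 5 and replaces surface catalysis by a homogeneous, metal-free diimide reduction (p-toluenesulfonylhydrazide, NaOAc, DME/H2O, reflux). Concerted transfer of two hydrogens to the unpolarised C=C should leave ester and arene untouched and return to the route at 6. No new compound is made on the way (none, F0).

Step 1 (esterification). Conversion may stop short at equilibrium, or hot acid may cause self-etherification of the alcohol or migration of the terminal alkene, which would hand wrong alkene isomers to step 2. The fallback sets out from 1 and uses irreversible acylation instead of an acid-catalysed equilibrium. Oxalyl chloride with catalytic DMF (CH2Cl2, 0 °C to rt) should convert 1 into undec-10-enoyl chloride F3. Treatment of F3 with 2, Et3N and catalytic DMAP (CH2Cl2, 0 °C to rt) should give the ester and return to the route at 3.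

Further compounds
F1 | step 2 | 2-phenylethyl 10-oxodecanoate | O=CCCCCCCCCC(=O)OCCc1ccccc1
F2 | step 2 | 2-phenylethyl (Z)-hexacos-10-enoate | CCCCCCCCCCCCCCC/C=C\CCCCCCCCC(=O)OCCc1ccccc1
F0 | step 3 | none | none
F3 | step 1 | undec-10-enoyl chloride | C=CCCCCCCCCC(=O)Cl
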